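## Structural features

The target is an ether between two terpenoid-sized halves: a trans-fused eudesmane (rings A and B, with a 2-hydroxypropan-2-yl group on C7) and the biaryl diol honokiol (rings C and D), joined by a single bond from C4 of ring A to the oxygen on C2 of ring C. Ring C carries this oxygen ortho to the biaryl bond and an allyl group para to the oxygen; ring D carries a free hydroxyl para to the biaryl bond and a second allyl group ortho to that hydroxyl, and because the axis has only one ortho substituent it rotates freely and is not a stereo element. All four stereocentres are R: C4, C5 and C10 are contiguous and C7 lies one methylene from C5, with 5α-H, an axial 10β-methyl, an equatorial 7β side chain and an equatorial 4α-oxygen whose geminal methyl is axial and syn to the C10 methyl. The fragile groups are the tertiary alkyl aryl ether at C4 (it ionises under acid and then sheds a proton to give eudesmol-type alkenes), the tertiary C11 alcohol (it dehydrates under the same conditions), the two terminal allyl groups (they slip into conjugation under metal hydrides or strong base) and the electron-rich free phenol. The real difficulty is the fully substituted C4–O bond: it lies next to the ring fusion, it has to be made on the more hindered of the two phenolic oxygens of the biaryl, and its configuration must be fixed at a carbon without hydrogen. The key step exploits the fact that removing the C2–C3 bond of ring A and the C4–O bond leaves a vinyl group (C1=C2) on C10 and an isopropenyl group (C3=C4) on C5, that is, the hexa-1,5-diene C2=C1–C10–C5–C4=C3 of an elemane in which ring B and the centres C5, C7 and C10 are already complete.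

## Logic of the disconnections

11 ⇒ 10. The bond between C5 of ring C and its allyl CH2 is cut. A terminal alkene on this arene would compete with the diene for divalent palladium in the key step and would be exposed to isomerisation in every later palladium step, so its place is held by a chlorine atom that is inert in both earlier metal-catalysed steps. The gain is an intermediate with one allyl group and a robust handle. The forward step must activate an electron-rich aryl chloride under mild basic conditions and leave both terminal alkenes, the free phenol and the acid-sensitive tertiary ether unchanged.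

10 ⇒ 4 + 9. The biaryl bond between C1 of ring C and C1' of ring D is cut. This is the most convergent cut: the phenol and the allyl group of ring D are prepared on a small fragment, and the ring D hydroxyl is never present when the C4 cation is generated. The gain is two fragments of comparable size and a key-step nucleophile with a single hydroxyl. The forward step must couple at the bromide and not at the chloride of 4, ortho to a bulky tertiary alkoxy group, with a free phenol and a tertiary alcohol present.

4 ⇒ 1 + 2 (through 3). Two bonds are cut at once, C2–C3 of ring A and C4–O. This removes ring A, the quaternary stereocentre C4 and the hindered ether in one operation. What remains is a monocyclic chiral-pool 1,5-diene that already has C5, C7 and C10 correct, and a dihalophenol whose two halogens encode the later positions of ring D and of the allyl group. The demand on the forward step is high: the alkene–alkene bond must form 6-endo through a chair, the oxygen of 2 must take the C4 cation from the α face before it loses a proton or fragments, and the carbon–palladium bond of 3 must be cleaved by a proton and not by β-hydride elimination.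

9 ⇒ 8. The C–B bond on ring D is cut back to a C–Br bond, because an aryl bromide para to a hydroxyl is the most accessible precursor of the boronate and tolerates the free phenol and the allyl group. The gain is a simple bromophenol. The forward borylation must not let 9 couple with unreacted 8, which calls for a weak, non-aqueous base.

8 ⇒ 6 (through 7). The bond between the ring carbon ortho to oxygen and the allyl CH2 is cut and the allyl group is returned to oxygen, the retron of an aromatic Claisen rearrangement. There is no regiochemical choice, since the para position is blocked by bromine and the two ortho positions are equivalent. The forward step needs only heat, and the aryl bromide must survive about 200 °C.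

6 ⇒ 5. The O–allyl bond is cut, leaving a commodity bromophenol and an allyl halide. The forward O-alkylation must avoid C-alkylation, which a carbonate base in a polar aprotic solvent ensures.

## Other disconnections considered

Alternative 1: The cut removes C1–C2 and C5–C10, opening both carbocycles to the acyclic triene A1, 2-[(3E,6R)-3,9-dimethyldeca-1,3,9-trien-6-yl]propan-2-ol. Heating A1 would close rings A and B in one intramolecular Diels–Alder reaction and give α-eudesmol A2, with the C3=C4 alkene next to the carbon that must carry the ether.
- In its favour: the step is concerted, metal-free and redox-neutral, it forms two rings and two stereocentres (C5, C10) at once, and it does not depend on the supply of 1.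
- Against it: the dienophile is an unactivated 1,1-disubstituted alkene and the diene is unactivated, so high temperature would be needed. Only the remote C7 centre would steer the facial and the cis/trans outcome at the ring fusion. A2 still lacks the C4–O bond, and Markovnikov addition of hindered 2 to a trisubstituted alkene would need acid, under which the product ether ionises again; the C4 configuration would rest on the same cation as in the chosen plan.
- Comparison: on mechanism the alternative is the better of the two, because its key step is an established pericyclic reaction while step 1 is new. On structure the chosen plan is ahead, since 1 supplies ring B and three stereocentres and ring A is closed together with the C4–O bond. On step economy the chosen plan is ahead, since A1 needs several steps and the hardest bond still follows A2.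

Alternative 2: Here ring C itself is disconnected. Two C–C bonds of the arene are cut so that the C4 oxygen carries an alkyne with ring D on its far carbon (ynol ether A3), and the other four ring carbons come from methyl coumalate A4. An inverse-electron-demand [4+2] cycloaddition of A3 with A4 followed by decarboxylative loss of the lactone bridge would give the benzoate A5, with ring D ortho and the ester para to the ether oxygen.
- In its favour: the arene is grown on an oxygen already attached to C4, so no hindered C–O bond is made at the arene stage. The substitution pattern follows from polarity, since the nucleophilic alkyne carbon (the one bearing ring D) bonds to C6 of the pyranone; this regiocontrol is the equal of the halogen-based control in the chosen plan. The biaryl bond needs no cross-coupling.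
- Against it: A3 already contains the C4–O bond and the C4 stereocentre, so the central problem is moved and not solved. A tertiary-alkyl ynol ether can fragment by a retro-ene path to a ketene and an alkene on warming, in competition with the cycloaddition. A5 still needs the ester turned into an allyl group (reduction, activation, vinylation) and two silyl groups removed.
- Comparison: on mechanism the alternative is the better, since pyranone–alkyne benzannulation is known chemistry. On structure it does not address the C4 ether at all. On step economy it is clearly longer.

Alternative 3: The cut goes back to the acyclic C15 chain: C6–C7 and C5–C10 plus both C–O bonds, leaving (2E,6E)-farnesyl diphosphate A6. A recombinant, magnesium-dependent cryptomeridiol synthase would ionise A6, close the ten-membered ring and then the decalin, and hydrate C11 and C4 to give cryptomeridiol A7.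
- In its favour: one aqueous step would make both rings and all four stereocentres under enzyme control. For the C4 configuration this is better than the substrate control of step 1, and in steps to a C4-oxygenated eudesmane it is the equal of the chosen plan (one step). The cascade runs through the same C4 cation that step 1 aims for.
- Against it: the active site delivers a hydroxyl, not a hindered halophenol, so A7 stops at the C4 carbinol. One of two tertiary alcohols must then be arylated selectively (protection of C11, arylation of a hindered alkoxide, deprotection) before the two cross-couplings. Substrate cost and enzyme production limit scale.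
- Comparison: on structure both plans arrive at the same trans-eudesmane with the same configuration. On mechanism the alternative is better precedented and better controlled. On step economy the chosen plan is shorter, because the aryl ether is formed in the ring-closing step itself.

Key step: step 1

Assumption: natural (−)-elemol is taken as a purchasable single enantiomer whose C5, C7 and C10 centres map onto the (5R,7R,10R) centres of the target, so only C4 remains to be set; eudesmane numbering is used for 1 as well.

## Route

Step 1
Reactants: 1 (−)-elemol, 2-[(1R,3S,4S)-4-ethenyl-4-methyl-3-(prop-1-en-2-yl)cyclohexyl]propan-2-ol; 2 2-bromo-4-chlorophenol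
Product: 4 (4R,5R,7R,10R)-4-(2-bromo-4-chlorophenoxy)eudesman-11-ol, via C1-palladated aryl ether 3 (not isolated)
Conditions: PdCl2(MeCN)2 (10 mol %), 2 (3 equiv), 4 Å MS, CH2Cl2, 0 °C to rt; Et3N quench
Reagents that add atoms: none
Why: Proposed new method: PdCl2(MeCN)2 should bind the unhindered vinyl group C1=C2 of 1, and C3, the CH2 terminus of the isopropenyl group, should attack C2 anti to palladium through a chair in which both alkenyl groups are equatorial on ring B; this 6-endo-trig closure of ring A gives an equatorial C1–Pd bond and a tertiary cation at C4. The closest known reaction types are the Cope rearrangement of hexa-1,5-dienes bearing a C2 substituent under PdCl2(RCN)2 catalysis, which runs through the same palladated cyclohexyl cation, and the proton-triggered transannular ring closure of the cyclodecadiene hedycaryol to C4-functionalised eudesmanes; intermolecular capture of this cation by a phenol has not been shown. Fragmentation of the cation would lead to hedycaryol, the strained and less stable Cope partner of 1, which returns to the same C4 cation through palladium or through trace-acid closure of C5–C10, so the cation is re-formed until the excess of 2 intercepts it. Addition of the oxygen of 2 to C4 gives 3, and the proton set free in that step cleaves the C1–Pd bond, closing a redox-neutral cycle that returns divalent palladium. The only new stereocentre, C4, is set by the substrate: the axial C10 methyl group shields the β (axial) face of the cation, so 2 should enter from the α (equatorial) face and leave the C4 methyl axial, while C5, C7 and C10 come from 1 untouched. The step needs O- over C-alkylation, which the two halogens of 2 secure by blocking the para and one ortho position and deactivating the ring, and it needs capture by 2 in preference to the C11 hydroxyl, which sits on an equatorial side chain that cannot reach C4 of the trans-decalin and is outnumbered by 2. It also needs protonolysis to outrun β-hydride elimination, which is helped by C10 being quaternary and by the equatorial C1–Pd bond having no syn-coplanar C2–H in the chair. Molecular sieves keep water from competing for the cation, and the Et3N quench removes acid before the tertiary ether of 4 can re-ionise.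

Step 2
Reactants: 5 4-bromophenol
Product: 6 1-bromo-4-(prop-2-en-1-yloxy)benzene
Conditions: allyl bromide, K2CO3, acetone, reflux
Reagents that add atoms: allyl bromide (3-bromoprop-1-ene), C=CCBr
Why: Williamson ether synthesis; the phenoxide formed with carbonate attacks the allylic bromide at oxygen in an SN2 reaction, and the aryl bromide is inert.

Step 3
Reactants: 6 1-bromo-4-(prop-2-en-1-yloxy)benzene
Product: 8 2-allyl-4-bromophenol, via 6-allyl-4-bromocyclohexa-2,4-dienone 7 (not isolated)
Conditions: N,N-diethylaniline, 200 °C
Reagents that add atoms: none
Why: Aromatic Claisen rearrangement; the [3,3]-sigmatropic shift places the allyl group on an ortho carbon (the two are equivalent and para is blocked by bromine) to give dienone 7, which tautomerises to the phenol.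

Step 4
Reactants: 8 2-allyl-4-bromophenol
Product: 9 2-(prop-2-en-1-yl)-4-(4,4,5,5-tetramethyl-1,3,2-dioxaborolan-2-yl)phenol
Conditions: B2pin2, Pd(dppf)Cl2 (3 mol %), KOAc, 1,4-dioxane, 85 °C
Reagents that add atoms: bis(pinacolato)diboron, CC1(C)OB(OC1(C)C)B1OC(C)(C)C(C)(C)O1
Why: Miyaura borylation of an aryl bromide; the weak acetate base activates the diboron reagent but not the product boronate, so coupling of 9 with 8 is suppressed, and free phenols and isolated terminal alkenes are tolerated.

Step 5
Reactants: 4 (4R,5R,7R,10R)-4-(2-bromo-4-chlorophenoxy)eudesman-11-ol; 9 2-(prop-2-en-1-yl)-4-(4,4,5,5-tetramethyl-1,3,2-dioxaborolan-2-yl)phenol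
Product: 10 (4R,5R,7R,10R)-4-{[5-chloro-4'-hydroxy-3'-(prop-2-en-1-yl)biphenyl-2-yl]oxy}eudesman-11-ol
Conditions: Pd(dppf)Cl2 (5 mol %), K2CO3, 1,4-dioxane/H2O, 80 °C
Reagents that add atoms: none
Why: Suzuki–Miyaura coupling; zerovalent palladium generated from Pd(dppf)Cl2 inserts into the C–Br bond of 4 much faster than into its C–Cl bond, the tertiary ether and both free hydroxyl groups are stable to aqueous carbonate, and no stereocentre is touched.

Step 6
Reactants: 10 (4R,5R,7R,10R)-4-{[5-chloro-4'-hydroxy-3'-(prop-2-en-1-yl)biphenyl-2-yl]oxy}eudesman-11-ol
Product: 11 (4R,5R,7R,10R)-4-{[4'-hydroxy-3',5-di(prop-2-en-1-yl)biphenyl-2-yl]oxy}eudesman-11-ol (target)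
Conditions: allylboronic acid pinacol ester, Pd(OAc)2 (5 mol %), XPhos (10 mol %), K3PO4, THF/H2O, 60 °C
Reagents that add atoms: allylboronic acid pinacol ester (2-allyl-4,4,5,5-tetramethyl-1,3,2-dioxaborolane), C=CCB1OC(C)(C)C(C)(C)O1
Why: Suzuki–Miyaura allylation of an aryl chloride; the bulky, electron-rich XPhos ligand lets zerovalent palladium insert into the electron-rich C–Cl bond at moderate temperature, the unsubstituted allyl boronate raises no regiochemical question, and phosphate base at 60 °C should leave both terminal alkenes unconjugated and the tertiary ether intact.

## Compound list

1 | (−)-elemol, 2-[(1R,3S,4S)-4-ethenyl-4-methyl-3-(prop-1-en-2-yl)cyclohexyl]propan-2-ol | C=C[C@]1(C)CC[C@@H](C(C)(C)O)C[C@H]1C(C)=C | starting material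
2 | 2-bromo-4-chlorophenol | Oc1ccc(Cl)cc1Br | starting material
3 | 4α-(2-bromo-4-chlorophenoxy)-1β-(chloropalladio)eudesman-11-ol (nitrile ligands on palladium not drawn) | Clc1ccc(O[C@]2(C)CC[C@@H]([Pd]Cl)[C@]3(C)CC[C@@H](C(C)(C)O)C[C@H]32)c(Br)c1 | intermediate
4 | (4R,5R,7R,10R)-4-(2-bromo-4-chlorophenoxy)eudesman-11-ol, 2-[(2R,4aR,8R,8aR)-8-(2-bromo-4-chlorophenoxy)-4a,8-dimethyldecahydronaphthalen-2-yl]propan-2-ol | Clc1ccc(O[C@]2(C)CCC[C@]3(C)CC[C@@H](C(C)(C)O)C[C@H]32)c(Br)c1 | intermediate
5 | 4-bromophenol | Oc1ccc(Br)cc1 | starting material
6 | 1-bromo-4-(prop-2-en-1-yloxy)benzene | C=CCOc1ccc(Br)cc1 | intermediate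
7 | 6-allyl-4-bromocyclohexa-2,4-dienone (racemic) | O=C1C=CC(Br)=CC1CC=C | intermediate
8 | 2-allyl-4-bromophenol | C=CCc1cc(Br)ccc1O | intermediate
9 | 2-(prop-2-en-1-yl)-4-(4,4,5,5-tetramethyl-1,3,2-dioxaborolan-2-yl)phenol | C=CCc1cc(B2OC(C)(C)C(C)(C)O2)ccc1O | intermediate
10 | (4R,5R,7R,10R)-4-{[5-chloro-4'-hydroxy-3'-(prop-2-en-1-yl)biphenyl-2-yl]oxy}eudesman-11-ol | Clc1ccc(O[C@]2(C)CCC[C@]3(C)CC[C@@H](C(C)(C)O)C[C@H]32)c(-c2ccc(O)c(CC=C)c2)c1 | intermediate
11 | (4R,5R,7R,10R)-4-{[4'-hydroxy-3',5-di(prop-2-en-1-yl)biphenyl-2-yl]oxy}eudesman-11-ol | C=CCc1ccc(O[C@]2(C)CCC[C@]3(C)CC[C@@H](C(C)(C)O)C[C@H]32)c(-c2ccc(O)c(CC=C)c2)c1 | target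

## Step count and least certain steps

Total: 6 steps. Longest linear sequence: 5 steps (steps 2, 3, 4, 5, 6; 5 → 6 → 8 → 9 → 10 → 11). The terpenoid line from 1 is 3 steps (1, 5, 6).

Step 1 (key step, proposed new method). The most likely failure is that the palladated cation is not intercepted by the weakly nucleophilic 2. The competing processes are:
- loss of a proton from C4, directly or after a hydride shift, to eudesmol-type alkenes;
- β-hydride elimination at C1–Pd, which reduces the catalyst to zerovalent palladium;
- re-ionisation of the tertiary ether by the acid that the capture releases;
- entry of 2 on the β face, giving poor facial selectivity.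

Fallback with known reactions only, setting out from 1 and coming back at 4: the hydroxyl of 1 is silylated with Et3SiOTf and 2,6-lutidine to give 11-O-triethylsilylelemol F1. Hg(OAc)2 in aqueous THF then effects the classical cyclisation of a 1,5-diene by divalent mercury with water as terminating nucleophile, giving 1β-(acetoxymercurio)-11-(triethylsilyloxy)eudesman-4α-ol F2, which is not isolated but reduced in the same flask with alkaline NaBH4 to 11-O-triethylsilylcryptomeridiol F3; a C4 epimer, should it form, would be separated here. The potassium alkoxide of F3 (KH, THF/DMSO) displaces fluoride from purchased 2-bromo-4-chloro-1-fluorobenzene in a nucleophilic aromatic substitution that leaves the C4–O bond, and so the configuration, untouched and gives 4α-(2-bromo-4-chlorophenoxy)-11-(triethylsilyloxy)eudesmane F4. Bu4NF in THF removes the silyl group and delivers 4. The approach changes from capture of a cation by the phenol to arylation of a preformed alkoxide, so the aryl–O bond and not the C4–O bond is made in the etherification.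

Step 6. The most likely failure is slow oxidative addition into the electron-rich chloride, so that at the temperature needed palladium hydride species move one or both terminal alkenes into conjugation, or the chloride is reduced. Fallback, setting out from 1 and coming back at 11, reverses the order of the two couplings by changing the spectator halogen. Step 1 is run with purchased 2-bromo-4-iodophenol in place of 2 and gives, through 4α-(2-bromo-4-iodophenoxy)-1β-(chloropalladio)eudesman-11-ol F5 (not isolated), 4α-(2-bromo-4-iodophenoxy)eudesman-11-ol F6. The iodide alone couples with allylboronic acid pinacol ester under Pd(PPh3)4 and CsF in THF at 50 °C to give 4α-(4-allyl-2-bromophenoxy)eudesman-11-ol F7. Suzuki–Miyaura coupling of F7 with 9 under the conditions of step 5 gives 11. Both couplings then use the two most reactive halides and catalysts of low activity, at the price of carrying the ring C allyl group through one more palladium step.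

Step 5. The most likely failure is protodeboronation of electron-rich 9 (boron para to a phenoxide) under aqueous base before it can transmetalate to the hindered arylpalladium; a more active catalyst used to compensate would erode the bromide/chloride selectivity. Fallback, setting out from 4 and coming back at 10, exchanges the roles of the partners. Miyaura borylation of the bromide of 4 (B2pin2, Pd(dppf)Cl2, KOAc, 1,4-dioxane, 90 °C; the chloride is left alone) gives 4α-[4-chloro-2-(4,4,5,5-tetramethyl-1,3,2-dioxaborolan-2-yl)phenoxy]eudesman-11-ol F8, whose boron sits on an arene that is not a phenoxide. F8 is then coupled with the unhindered bromophenol 8 (Pd(dppf)Cl2, K2CO3, 1,4-dioxane/H2O, 80 °C) to give 10.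

## Further compounds

F1 | step 1 | 11-O-triethylsilylelemol, triethyl({2-[(1R,3S,4S)-4-ethenyl-4-methyl-3-(prop-1-en-2-yl)cyclohexyl]propan-2-yl}oxy)silane | C=C[C@]1(C)CC[C@@H](C(C)(C)O[Si](CC)(CC)CC)C[C@H]1C(C)=C
F2 | step 1 | 1β-(acetoxymercurio)-11-(triethylsilyloxy)eudesman-4α-ol | O[C@]1(C)CC[C@@H]([Hg]OC(C)=O)[C@]2(C)CC[C@@H](C(C)(C)O[Si](CC)(CC)CC)C[C@H]21
F3 | step 1 | 11-O-triethylsilylcryptomeridiol, (4R,5R,7R,10R)-11-(triethylsilyloxy)eudesman-4-ol | O[C@]1(C)CCC[C@]2(C)CC[C@@H](C(C)(C)O[Si](CC)(CC)CC)C[C@H]21
F4 | step 1 | (4R,5R,7R,10R)-4-(2-bromo-4-chlorophenoxy)-11-(triethylsilyloxy)eudesmane | Clc1ccc(O[C@]2(C)CCC[C@]3(C)CC[C@@H](C(C)(C)O[Si](CC)(CC)CC)C[C@H]32)c(Br)c1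
F5 | step 6 | 4α-(2-bromo-4-iodophenoxy)-1β-(chloropalladio)eudesman-11-ol (nitrile ligands on palladium not drawn) | Ic1ccc(O[C@]2(C)CC[C@@H]([Pd]Cl)[C@]3(C)CC[C@@H](C(C)(C)O)C[C@H]32)c(Br)c1
F6 | step 6 | (4R,5R,7R,10R)-4-(2-bromo-4-iodophenoxy)eudesman-11-ol | Ic1ccc(O[C@]2(C)CCC[C@]3(C)CC[C@@H](C(C)(C)O)C[C@H]32)c(Br)c1
F7 | step 6 | (4R,5R,7R,10R)-4-[2-bromo-4-(prop-2-en-1-yl)phenoxy]eudesman-11-ol | C=CCc1ccc(O[C@]2(C)CCC[C@]3(C)CC[C@@H](C(C)(C)O)C[C@H]32)c(Br)c1
F8 | step 5 | (4R,5R,7R,10R)-4-[4-chloro-2-(4,4,5,5-tetramethyl-1,3,2-dioxaborolan-2-yl)phenoxy]eudesman-11-ol | Clc1ccc(O[C@]2(C)CCC[C@]3(C)CC[C@@H](C(C)(C)O)C[C@H]32)c(B2OC(C)(C)C(C)(C)O2)c1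
A1 | alternative 1 | 2-[(3E,6R)-3,9-dimethyldeca-1,3,9-trien-6-yl]propan-2-ol | C=C/C(C)=C/C[C@H](C(C)(C)O)CCC(C)=C
A2 | alternative 1 | α-eudesmol | CC1=CCC[C@]2(C)CC[C@@H](C(C)(C)O)C[C@H]21
A3 | alternative 2 | C4 ynol ether: (4R,5R,7R,10R)-4-({[4-(tert-butyldimethylsilyloxy)-3-(prop-2-en-1-yl)phenyl]ethynyl}oxy)-11-(triethylsilyloxy)eudesmane | C=CCc1cc(C#CO[C@]2(C)CCC[C@]3(C)CC[C@@H](C(C)(C)O[Si](CC)(CC)CC)C[C@H]32)ccc1O[Si](C)(C)C(C)(C)C
A4 | alternative 2 | methyl coumalate, methyl 2-oxo-2H-pyran-5-carboxylate | COC(=O)C1=COC(=O)C=C1
A5 | alternative 2 | methyl 4-(eudesmyloxy)-3-arylbenzoate, bis-silyl ether | C=CCc1cc(-c2cc(C(=O)OC)ccc2O[C@]2(C)CCC[C@]3(C)CC[C@@H](C(C)(C)O[Si](CC)(CC)CC)C[C@H]32)ccc1O[Si](C)(C)C(C)(C)C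
A6 | alternative 3 | (2E,6E)-farnesyl diphosphate | CC(C)=CCC/C(C)=C/CC/C(C)=C/COP(=O)(O)OP(=O)(O)O
A7 | alternative 3 | cryptomeridiol, (4R,5R,7R,10R)-eudesmane-4,11-diol | O[C@]1(C)CCC[C@]2(C)CC[C@@H](C(C)(C)O)C[C@H]21
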